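Readings and results were generated by integration with constants of no real substance; noise was put on by code.

**Same dose.** Elm at 12.0 min and ash at 6.00 min read 7.5% and 7.7% of Z, level within the scatter of 1 percentage point. Their doses, the charge of J times the time, are also close: 0.168 M·min and 0.174 M·min. This fits the reactions considered so far: with equivalents held, J + Q → E, Q + D → G and E + G → Z are bimolecular and follow dose, while D ⇌ L keeps its own clock.

| setting | elm | ash | cedar | alder | summer | autumn | winter | dawn | dusk | midnight |
|---|---|---|---|---|---|---|---|---|---|---|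
| J | 0.014 M | 0.029 M | 0.066 M | 0.050 M | 0.050 M | 0.050 M | 0.050 M | 0.012 M | 0.030 M | 0.080 M |
| D | 1 equiv | 1 equiv | 1 equiv | 1 equiv | 1.00 equiv | 1.00 equiv | 1.00 equiv | 1.00 equiv | 1.00 equiv | 1.00 equiv |
| Q | 1.05 equiv | 1.05 equiv | 1.05 equiv | 1.4 equiv | 1.05 equiv | 1.60 equiv | 4.20 equiv | 0.260 equiv | 0.700 equiv | 1.05 equiv |
| remark | run made earlier | run made earlier | run made earlier | run made earlier |  |  |  |  |  |  |
| time |  |  |  |  | 12 min | 12 min | 12 min | 12 min | 12 min | 12 min |

| run | time / min | Z / % |
|---|---|---|
| elm | 1.00 | 0 |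
| elm | 2.00 | 0 |
| elm | 3.00 | 0.5 |
| elm | 6.00 | 1.2 |
| elm | 12.0 | 7.5 |
| ash | 1.00 | 1.2 |
| ash | 2.00 | 0.1 |
| ash | 3.00 | 1.7 |
| ash | 6.00 | 7.7 |
| ash | 12.0 | 18.6 |
| cedar | 1.00 | 0.3 |
| cedar | 2.00 | 5.4 |
| cedar | 3.00 | 11.5 |
| cedar | 6.00 | 25.4 |
| cedar | 12.0 | 34.9 |
| alder | 1.00 | 0.9 |
| alder | 3.00 | 11.1 |
| alder | 6.00 | 25.7 |
| alder | 8.00 | 31.5 |
| alder | 12.0 | 37.6 |

(scatter of a reading: 1 percentage point)

* the flasks by amount of Z, in percent of the J charged, highest first, at 12 min (summer / autumn / winter / dawn / dusk / midnight)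
* the amount of Z, in percent of the J charged of the flask you put first, at 12 min
* the amount of Z, in percent of the J charged of the flask you put last, at 12 min

- the earlier runs were read with a standard deviation of 1 percentage point
- reactions considered so far: Q + D -> G; E + G -> Z; D <-> L; J + Q -> E

**First chain.** I reckon dawn, where Q at 0.260 equiv is the limiting reagent. Its dose, charge of J times time, is 0.144 M·min. Ash goes from 1.7% at 3.00 min to 7.7% at 6.00 min, so Z reads as dose to the power 2.18. E and G each take one Q, so I scale elm by the square of the Q equivalents, a factor 0.0613. That gives dawn 0.329%.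

**Weak link.** That power rests on a reading of 1.7% with a scatter of 1 point, taken on another clock than dawn's. Elm and ash at 12.0 min share dawn's clock and read 7.5% and 18.6%, which gives the power 1.25. I commit to 0.379% for dawn.

**The forecast.** It orders the flasks winter > autumn > midnight > summer > dusk > dawn, with top 75% (60% to 88%) and low 0.6% (0.1% to 2%). For dawn it says: “Z scales roughly as Q², and the solution is dilute”. My figure lies below its value for low, inside its range.

**The flask.** The order comes out winter > autumn > midnight > summer > dusk > dawn, with top 78.7% and low 0.472%, both inside the forecast's ranges.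

    Q + D → G (k = 0.0290 M⁻¹ s⁻¹)
    E + G → Z (k = 0.650 M⁻¹ s⁻¹)
    D ⇌ L (K = 3.20, k = 9.10 × 10⁻⁴ s⁻¹)
    J + Q → E (k = 0.0360 M⁻¹ s⁻¹)

**Dawn's clock.** In dawn at 4.67 min, D passes into L at 12 times the rate at which it passes with Q into G, counting the forward rate of the D step alone. By that step alone, both ways together, D and L relax in dawn with a half-life of 9.67 min, within the 12 min of the run, and at 12.0 min dawn holds 53.3% of its charged D and 0.00514 M of L.

**Second flask.** Dawn left until 50 min has dose 0.600 M·min, 4.17 times 0.144 M·min. Dawn's recipe at 0.048 M of J, read at 12 min, has 0.576 M·min, so the dose reckoning puts these two flasks close together. The computed values are 4.67% and 5.60%, the flask left until 50 min reading lower.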